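## Structural features

- The target is (+)-catechin, with its 2,3-trans ring C and flavan C2 (R) and C3 (S) intact. Ring A carries two identical 2,4,7-trimethyloctahydro-1H-cyclopenta[c]pyridine units at flavan C6 and C8, each bound through its C1.
- Each unit is a cis-fused piperidine (C1–N2–C3–C4–C4a–C7a) and cyclopentane (C4a–C5–C6–C7–C7a). It has five stereocentres, (1R,4R,4aR,7S,7aR); C4, C4a, C7a and C1 are contiguous and C7 adjoins C7a.
- The aryl group on C1 and the methyl groups on C4 and C7 all stand cis to the ring-fusion hydrogens H4a and H7a, that is, on the convex face of the bicycle.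
- Ring A is hexasubstituted, and each aryl–C1 bond is flanked by two oxygen atoms, so every reaction at C1 or at the arene carbon is sterically hindered.
- Fragile groups are the free catechol and phloroglucinol hydroxyls (air and base), the benzylic C1–N bonds ortho and para to phenolic oxygen (a Mannich-base motif that can ionise), and the benzylic flavan C2–O1 bond.
- The real difficulty is to set ten stereocentres in two copies on a crowded arene, remote from the flavan stereocentres, so that control must come from within each arm.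
- The key step exploits the following feature. If N2 is removed and C1 is joined to C3, each piperidine becomes a cyclopentanone fused at C4a–C7a to the cyclopentane. The C1=C7a enone of that cis-bicyclo[3.3.0]octan-3-one is the [2+2+1] adduct of an aryl alkyne (C1≡C7a), a tethered alkene (C4a=C4) and CO (C3), with C7 as the propargylic stereocentre.

## Logic of the disconnections

**25 ⇒ 24.** The five O–H groups become O–CH2OCH3 acetals. The free polyphenol is air- and base-sensitive, and its phenoxide would open ring C. The acetals tolerate bases, hydrides, organometallics and cobalt carbonyls. The forward step must remove them with acid without ionising the benzylic C1–N bonds.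

**24 ⇒ 23.** The two C3 methylene groups become lactam carbonyls. This makes N2 non-basic and leaves C4 as the only enolisable carbon of each arm. The forward hydride reduction must not disturb C4.

**23 ⇒ 22.** The two C4–CH3 bonds are cut. Two stereocentres disappear. The forward enolate alkylation must take place on the convex face, once per arm.

**22 ⇒ 21.** The two N–CH3 bonds are cut, leaving secondary lactams. The forward step is a plain N-alkylation.

**21 ⇒ 19 ⇒ 18.** The C1–N2 and N2–C3 bonds are cut and C1 is rejoined to C3. The heterocycle becomes a cyclopentanone whose C1 is an epimerisable α-carbon. The forward steps need an oxime with the hydroxyl anti to C1, and migration of C1 with retention rather than fragmentation.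

**18 ⇒ 16.** The C1–H and C7a–H bonds are cut to give the C1=C7a enone. Two stereocentres per arm are removed. Forward, hydrogen must reach C7a cis to H4a, and C1 is then set by equilibration.

**16 ⇒ 14 (key).** In each arm C4a–C7a, C3–C4 and C1–C3 are cut. Four rings and six bonds are removed, and each arm is left with C7 as its only stereocentre. The forward cycloaddition must set C4a relative to C7 and must tolerate an alkyne flanked by two ortho oxygens.

**14 ⇒ 13 + 10.** The two aryl–alkynyl bonds at flavan C6 and C8 are cut. The target divides into a chiral-pool arene and two copies of a C8 enyne. The forward coupling must succeed twice at a di-ortho-oxygenated iodide.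

**13 ⇒ 12 ⇒ 11.** The two C–I bonds and then the five acetal O–C bonds are cut. Ring A is the only strongly activated ring, and flavan C6 and C8 are its only free positions, so the regiochemistry is built in.

**10 ⇒ 9 ⇒ 8.** The terminal alkyne carbon is removed, then the aldehyde is traced to the primary alcohol. The forward one-carbon homologation must not epimerise the α-stereocentre.

**8 ⇒ 7 ⇒ 4 + 5.** The bond between the methylene next to the stereocentre and the allyl CH2 is cut. The forward step is an sp3–sp3 coupling of a sulfonate with the allyl nucleophile 6, made from 5.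

**4 ⇒ 3 ⇒ 2 ⇒ 1.** Only functional groups change. The two oxygenated arms of 1 are told apart by protection. Which arm becomes the alkyne decides the configuration of C7.

## Other disconnections considered

**Alternative 1:** Ring A is cut at flavan C5–C6 and C8–C8a. This gives the C2-symmetric ketone A1 (the alkaloid units on both α-carbons) and the 2-substituted malonyl dichloride A2, which carries the future ring C atoms as a cyclic carbonate. Forward, double C-acylation of A1 by A2 and enolisation would give phloroglucinol A3. Ring C would then close by attack of a flanking phenol on the benzylic carbonate carbon with inversion (A3 is S there), followed by ester cleavage.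
- In favour: the route is highly convergent. The 6,8-pattern is built in. The two phenols that flank the side chain of A3 are equivalent, so ring C closure has no regiochemical issue. The alkaloid units arrive complete, so no late nitrogen insertion is needed. On these points it is the better plan.
- Against: a ketone with basic β-amino groups is prone to retro-Mannich loss of C1 configuration. Tertiary amines and a malonyl dichloride with an α-hydrogen are expected to give ketenes. Ketones normally react with malonyl dichlorides through oxygen to give 4-hydroxy-2-pyranones, not carbocycles. Ring C and its two stereocentres, which (+)-catechin supplies for nothing, must be built again.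
- Comparison: mechanistically the ring A annulation is much less secure than a Pauson–Khand reaction, and the step count is unlikely to be lower once A1 and A2 are made.

**Alternative 2:** Each cyclopentane is cut at C4a–C5. Forward, reductive decarboxylation of the bis(N-hydroxyphthalimide ester) A4 would give primary C5 radicals. These add 5-exo to C4a of the α-methyl unsaturated lactams, and the C4 radical is then reduced, giving A5.
- In favour: A5 is the same compound as 23, so the endgame is identical (equal). The radical closure is little affected by the crowded arene, is expected to give the cis ring fusion, and leaves C4 correctable by enolisation. It also avoids the enone reduction and the Beckmann step, the two weakest steps after the key step here (better).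
- Against: A4 must already hold C1, C7a and the acyclic C7 in each arm. The trans C1/C7a relation and C7 would have to be built twice on the hindered arene by stepwise, non-convergent chemistry.
- Comparison: the chosen plan sets C4a in the same step that makes four rings, and needs only C7 beforehand. It should be shorter overall, at the price of a riskier ring-forming step.

**Alternative 3:** Ring C is cut at C3=C4 after retro-hydroboration. Forward, the diene A6, as its bis-ammonium salt, would be closed by the second-generation Hoveyda–Grubbs catalyst to the flav-3-ene A7 with loss of ethylene. Hydroboration–oxidation would then place the 3-hydroxyl trans to the C2 aryl group.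
- In favour: the metathesis is catalytic and better precedented than a double Pauson–Khand reaction on a hindered aryl alkyne (better as a single step). The trans selectivity of flav-3-ene hydroboration is also well founded.
- Against: it rebuilds a ring that is commercially available with both stereocentres. It needs an enantiopure, easily ionised 1-arylallyl ether. Borane and peroxide would have to be used in the presence of two amines and free phenols. The alkaloid units, which are the real problem, are not addressed.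
- Comparison: it is longer and solves the easier half of the structure.

Key step: step 11

Remarks on the chemistry:
- C1–C7a are the locants of the cyclopenta[c]pyridine units; flavan positions are written "flavan C…". The target is taken as the free base.
- From the (R)-ester 1, the hydroxymethyl carbon must become the alkyne-bearing carbon and the ester carbon the allylated methylene. The opposite assignment would give the (R)-enyne and the C7-epimeric series.
- The C4 methyl group is introduced after ring expansion, on the lactam enolate. In the ketone both C1 and C4 are enolisable, and a C4 substituent would blur the oxime geometry.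

## Route

Step 1
Reactants: 1 methyl (R)-3-hydroxy-2-methylpropanoate
Product: 2 methyl (R)-3-[(tert-butyldimethylsilyl)oxy]-2-methylpropanoate
Conditions: TBSCl, imidazole, CH2Cl2, 0 → 23 °C
Reagents that add atoms: tert-butyldimethylsilyl chloride, CC(C)(C)[Si](C)(C)Cl
Why: Silylation of the primary alcohol; it distinguishes the two oxygenated arms so that the ester carbon can become the chain methylene.

Step 2
Reactants: 2 methyl (R)-3-[(tert-butyldimethylsilyl)oxy]-2-methylpropanoate
Product: 3 (S)-3-[(tert-butyldimethylsilyl)oxy]-2-methylpropan-1-ol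
Conditions: i-Bu2AlH (2.3 equiv), CH2Cl2, −78 → 0 °C; aq. potassium sodium tartrate
Reagents that add atoms: none
Why: Hydride reduction of the ester to the primary alcohol; the stereocentre is untouched (the descriptor changes only through priorities), and low temperature suppresses silyl migration.

Step 3
Reactants: 3 (S)-3-[(tert-butyldimethylsilyl)oxy]-2-methylpropan-1-ol
Product: 4 (R)-3-[(tert-butyldimethylsilyl)oxy]-2-methylpropyl 4-methylbenzenesulfonate
Conditions: TsCl, Et3N, DMAP (cat.), CH2Cl2, 0 → 23 °C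
Reagents that add atoms: 4-methylbenzenesulfonyl chloride, Cc1ccc(cc1)S(=O)(=O)Cl
Why: Sulfonylation of the primary alcohol gives the leaving group for the sp3–sp3 coupling.

Step 4
Reactants: 4 (R)-3-[(tert-butyldimethylsilyl)oxy]-2-methylpropyl 4-methylbenzenesulfonate; 5 allyl bromide
Product: 7 (S)-tert-butyldimethyl[(2-methylhex-5-en-1-yl)oxy]silane, via allylmagnesium bromide 6 (not isolated)
Conditions: 5, Mg, Et2O, 0 °C; then 4, CuI (10 mol%), THF, −20 → 23 °C
Reagents that add atoms: none
Why: Copper-catalysed coupling of a Grignard reagent with a primary sulfonate; the displacement is at the methylene, not at the stereocentre.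

Step 5
Reactants: 7 (S)-tert-butyldimethyl[(2-methylhex-5-en-1-yl)oxy]silane
Product: 8 (S)-2-methylhex-5-en-1-ol
Conditions: n-Bu4NF, THF, 0 → 23 °C
Reagents that add atoms: none
Why: Fluoride cleavage of the silyl ether; the alkene and the stereocentre are inert.

Step 6
Reactants: 8 (S)-2-methylhex-5-en-1-ol
Product: 9 (S)-2-methylhex-5-enal
Conditions: Dess–Martin periodinane, CH2Cl2, 0 → 23 °C; used at once as a cold solution
Reagents that add atoms: none
Why: Mild periodinane oxidation stops at the aldehyde under nearly neutral conditions, which protects the α-stereocentre.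

Step 7
Reactants: 9 (S)-2-methylhex-5-enal
Product: 10 (S)-3-methylhept-6-en-1-yne
Conditions: MeC(O)C(N2)P(O)(OMe)2, K2CO3, MeOH, 0 → 23 °C
Reagents that add atoms: dimethyl (1-diazo-2-oxopropyl)phosphonate, CC(=O)C(=[N+]=[N-])P(=O)(OC)OC
Why: Seyferth–Gilbert homologation in the Ohira–Bestmann form; the mild carbonate base at 0 °C is chosen so that the α-methyl aldehyde reacts faster than it enolises.

Step 8
Reactants: 11 (+)-catechin
Product: 12 (2R,3S)-2-[3,4-bis(methoxymethoxy)phenyl]-3,5,7-tris(methoxymethoxy)chromane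
Conditions: MeOCH2Cl (excess), i-Pr2NEt, CH2Cl2–DMF, 0 → 40 °C
Reagents that add atoms: chloromethyl methyl ether, COCCl
Why: Williamson-type acetalisation of the four phenols and the 3-hydroxyl; an amine base avoids the phenoxide-driven opening of ring C that would epimerise flavan C2.

Step 9
Reactants: 12 (2R,3S)-2-[3,4-bis(methoxymethoxy)phenyl]-3,5,7-tris(methoxymethoxy)chromane
Product: 13 (2R,3S)-2-[3,4-bis(methoxymethoxy)phenyl]-6,8-diiodo-3,5,7-tris(methoxymethoxy)chromane
Conditions: NIS (2.1 equiv), DMF, 0 → 23 °C, dark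
Reagents that add atoms: N-iodosuccinimide, O=C1CCC(=O)N1I
Why: Electrophilic aromatic iodination; the tri-oxygenated ring A is far more reactive than ring B, and flavan C6 and C8 are its only free positions.

Step 10
Reactants: 13 (2R,3S)-2-[3,4-bis(methoxymethoxy)phenyl]-6,8-diiodo-3,5,7-tris(methoxymethoxy)chromane; 10 (S)-3-methylhept-6-en-1-yne (3 equiv)
Product: 14 (2R,3S)-2-[3,4-bis(methoxymethoxy)phenyl]-3,5,7-tris(methoxymethoxy)-6,8-bis[(3S)-3-methylhept-6-en-1-yn-1-yl]chromane
Conditions: Pd(PPh3)4 (10 mol%), CuI (20 mol%), i-Pr2NH–DMF, 70 °C, degassed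
Reagents that add atoms: none
Why: Twofold Sonogashira coupling; aryl iodides are used because oxidative addition to the electron-rich, di-ortho-oxygenated ring is the slow step, and the terminal alkene is a spectator.

Step 11
Reactants: 14 (2R,3S)-2-[3,4-bis(methoxymethoxy)phenyl]-3,5,7-tris(methoxymethoxy)-6,8-bis[(3S)-3-methylhept-6-en-1-yn-1-yl]chromane
Product: 16 (2R,3S)-2-[3,4-bis(methoxymethoxy)phenyl]-3,5,7-tris(methoxymethoxy)-6,8-bis[(4S,6aR)-4-methyl-2-oxo-1,2,4,5,6,6a-hexahydropentalen-3-yl]chromane, via bis(hexacarbonyldicobalt–alkyne) complex 15 (not isolated)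
Conditions: Co2(CO)8 (2.3 equiv), CH2Cl2, 23 °C; then N-methylmorpholine N-oxide (12 equiv), 0 → 23 °C
Reagents that add atoms: dicobalt octacarbonyl (source of C3 and its oxygen in each arm), O=C=[Co](=C=O)(=C=O)(=C=O)[Co](=C=O)(=C=O)(=C=O)=C=O
Why: Each alkyne binds Co2(CO)8 with loss of two CO to give the C2Co2(CO)6 cluster 15 (zerovalent cobalt), and the N-oxide then oxidises a CO ligand to CO2 and frees a site for the tethered alkene. Alkene insertion into the Co–C7a bond forms C4a–C7a and closes the cyclopentane (C7a–C7–C6–C5–C4a) in a 5-exo sense. CO insertion into the Co–C4 bond forms C3–C4, and reductive elimination forms C1–C3 and closes the cyclopentenone (C1–C7a–C4a–C4–C3). The closest known reaction type is the intramolecular Pauson–Khand reaction of 1-aryl 1,6-enynes that carry a propargylic substituent. Regiochemistry is fixed by the tether: C7a bonds to the internal alkene carbon and the aryl-bearing C1 to CO. The one new stereocentre per arm, C4a, is controlled by C7: in the insertion transition state the C7 methyl group turns away from the aryl group on C1 (allylic 1,3-strain in the developing C1=C7a unit) and so ends on the face that carries H4a, which should give the (4S,6aR) enone. The two arms are insulated from each other and from the flavan stereocentres, so the same sense is expected twice. The step needs this facial selectivity and chemoselectivity for the enyne over the acetals and aryl ethers; the bulky di-ortho-oxygenated aryl group should raise the facial preference but slow the insertion, hence the N-oxide promoter and not heat.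

Step 12
Reactants: 16 (2R,3S)-2-[3,4-bis(methoxymethoxy)phenyl]-3,5,7-tris(methoxymethoxy)-6,8-bis[(4S,6aR)-4-methyl-2-oxo-1,2,4,5,6,6a-hexahydropentalen-3-yl]chromane
Product: 18 (2R,3S)-2-[3,4-bis(methoxymethoxy)phenyl]-3,5,7-tris(methoxymethoxy)-6,8-bis[(1R,3aR,6S,6aR)-6-methyl-2-oxooctahydropentalen-1-yl]chromane, via C1-epimer mixture of the bis-ketone 17 (not isolated)
Conditions: Mn(dpm)3 (dpm = dipivaloylmethanate, 20 mol%), PhSiH3, i-PrOH–CH2Cl2, 23 °C, Ar; then K2CO3, MeOH, 23 °C
Reagents that add atoms: none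
Why: Metal-hydride hydrogen-atom-transfer conjugate reduction: a hydrogen atom adds to C7a and leaves the C1 radical (α to C3=O and benzylic), which is reduced and protonated. H7a should end cis to H4a because a trans-fused bicyclo[3.3.0]octane is strongly disfavoured. Carbonate then equilibrates C1, α to the ketone, to the convex-face aryl epimer, trans to the C7a–C7 bond.

Step 13
Reactants: 18 (2R,3S)-2-[3,4-bis(methoxymethoxy)phenyl]-3,5,7-tris(methoxymethoxy)-6,8-bis[(1R,3aR,6S,6aR)-6-methyl-2-oxooctahydropentalen-1-yl]chromane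
Product: 19 (2R,3S)-2-[3,4-bis(methoxymethoxy)phenyl]-3,5,7-tris(methoxymethoxy)-6,8-bis[(1R,2E,3aR,6S,6aR)-2-(hydroxyimino)-6-methyloctahydropentalen-1-yl]chromane
Conditions: NH2OH·HCl, pyridine, EtOH, 60 °C
Reagents that add atoms: hydroxylamine hydrochloride, [NH3+]O.[Cl-]
Why: Oxime condensation; the hydroxyl should settle anti to the bulky aryl-bearing C1 and syn to the C4 methylene (E), the geometry that the rearrangement needs, and the pyridine buffer spares the acetals.

Step 14
Reactants: 19 (2R,3S)-2-[3,4-bis(methoxymethoxy)phenyl]-3,5,7-tris(methoxymethoxy)-6,8-bis[(1R,2E,3aR,6S,6aR)-2-(hydroxyimino)-6-methyloctahydropentalen-1-yl]chromane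
Product: 21 (2R,3S)-2-[3,4-bis(methoxymethoxy)phenyl]-3,5,7-tris(methoxymethoxy)-6,8-bis[(1R,4aR,7S,7aR)-7-methyl-3-oxooctahydro-1H-cyclopenta[c]pyridin-1-yl]chromane, via bis(oxime O-tosylate) 20 (not isolated)
Conditions: TsCl, Et3N, DMAP (cat.), CH2Cl2, 0 °C; then THF–aq. NaHCO3, 50 °C
Reagents that add atoms: water, O
Why: Beckmann rearrangement of the oxime sulfonate under non-acidic conditions: the C1–C3 bond anti to the leaving group shifts to nitrogen with retention at C1, and water captures the imidoyl intermediate. The cyclopentanone becomes the six-membered lactam and the temporary C1–C3 bond is cut.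

Step 15
Reactants: 21 (2R,3S)-2-[3,4-bis(methoxymethoxy)phenyl]-3,5,7-tris(methoxymethoxy)-6,8-bis[(1R,4aR,7S,7aR)-7-methyl-3-oxooctahydro-1H-cyclopenta[c]pyridin-1-yl]chromane
Product: 22 (2R,3S)-2-[3,4-bis(methoxymethoxy)phenyl]-3,5,7-tris(methoxymethoxy)-6,8-bis[(1R,4aR,7S,7aR)-2,7-dimethyl-3-oxooctahydro-1H-cyclopenta[c]pyridin-1-yl]chromane
Conditions: NaH, MeI, THF–DMF, 0 → 23 °C
Reagents that add atoms: methyl iodide, CI
Why: N-Alkylation of the lactam anions; the N–H groups are the only sites acidic enough for NaH, so C4 is not touched.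

Step 16
Reactants: 22 (2R,3S)-2-[3,4-bis(methoxymethoxy)phenyl]-3,5,7-tris(methoxymethoxy)-6,8-bis[(1R,4aR,7S,7aR)-2,7-dimethyl-3-oxooctahydro-1H-cyclopenta[c]pyridin-1-yl]chromane
Product: 23 (2R,3S)-2-[3,4-bis(methoxymethoxy)phenyl]-3,5,7-tris(methoxymethoxy)-6,8-bis[(1R,4R,4aS,7S,7aR)-2,4,7-trimethyl-3-oxooctahydro-1H-cyclopenta[c]pyridin-1-yl]chromane
Conditions: LiN(i-Pr)2 (2.6 equiv), THF, −78 °C; MeI, −78 → −40 °C
Reagents that add atoms: methyl iodide, CI
Why: Lactam enolate alkylation at C4, now the only enolisable carbon; methyl iodide should approach anti to the C4a–C5 bond (convex face, cis to H4a), which sets 4R. The 4aS descriptor reflects a priority change only.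

Step 17
Reactants: 23 (2R,3S)-2-[3,4-bis(methoxymethoxy)phenyl]-3,5,7-tris(methoxymethoxy)-6,8-bis[(1R,4R,4aS,7S,7aR)-2,4,7-trimethyl-3-oxooctahydro-1H-cyclopenta[c]pyridin-1-yl]chromane
Product: 24 (2R,3S)-2-[3,4-bis(methoxymethoxy)phenyl]-3,5,7-tris(methoxymethoxy)-6,8-bis[(1R,4R,4aR,7S,7aR)-2,4,7-trimethyloctahydro-1H-cyclopenta[c]pyridin-1-yl]chromane
Conditions: LiAlH4, THF, 66 °C; H2O, aq. NaOH work-up
Reagents that add atoms: none
Why: Hydride reduction of the tertiary lactams to the N-methylpiperidines (C3=O to CH2); acetals and aryl ethers are inert and no stereocentre is involved.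

Step 18
Reactants: 24 (2R,3S)-2-[3,4-bis(methoxymethoxy)phenyl]-3,5,7-tris(methoxymethoxy)-6,8-bis[(1R,4R,4aR,7S,7aR)-2,4,7-trimethyloctahydro-1H-cyclopenta[c]pyridin-1-yl]chromane
Product: 25 (2R,3S)-2-(3,4-dihydroxyphenyl)-6,8-bis[(1R,4R,4aR,7S,7aR)-2,4,7-trimethyloctahydro-1H-cyclopenta[c]pyridin-1-yl]chromane-3,5,7-triol (CNP0284716.2)
Conditions: HCl, MeOH, 40 °C, Ar; then aq. NaHCO3 to pH 8
Reagents that add atoms: none
Why: Acid-catalysed acetal exchange with methanol removes the five methoxymethyl groups as dimethoxymethane; the amines are held as ammonium ions during the reaction and neutralisation under argon frees the base.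

## Compound list

1 | methyl (R)-3-hydroxy-2-methylpropanoate | COC(=O)[C@@H](CO)C | starting material
2 | methyl (R)-3-[(tert-butyldimethylsilyl)oxy]-2-methylpropanoate | COC(=O)[C@@H](CO[Si](C)(C)C(C)(C)C)C | intermediate
3 | (S)-3-[(tert-butyldimethylsilyl)oxy]-2-methylpropan-1-ol | OC[C@@H](CO[Si](C)(C)C(C)(C)C)C | intermediate
4 | (R)-3-[(tert-butyldimethylsilyl)oxy]-2-methylpropyl 4-methylbenzenesulfonate | Cc1ccc(cc1)S(=O)(=O)OC[C@@H](CO[Si](C)(C)C(C)(C)C)C | intermediate
5 | allyl bromide (3-bromoprop-1-ene) | C=CCBr | starting material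
6 | allylmagnesium bromide | C=CC[Mg]Br | intermediate
7 | (S)-tert-butyldimethyl[(2-methylhex-5-en-1-yl)oxy]silane | C=CCC[C@@H](CO[Si](C)(C)C(C)(C)C)C | intermediate
8 | (S)-2-methylhex-5-en-1-ol | C=CCC[C@@H](CO)C | intermediate
9 | (S)-2-methylhex-5-enal | C=CCC[C@@H](C=O)C | intermediate
10 | (S)-3-methylhept-6-en-1-yne | C#C[C@@H](C)CCC=C | intermediate
11 | (+)-catechin, (2R,3S)-2-(3,4-dihydroxyphenyl)chromane-3,5,7-triol | Oc1cc(O)cc2c1C[C@H](O)[C@@H](c1ccc(O)c(O)c1)O2 | starting material
12 | (2R,3S)-2-[3,4-bis(methoxymethoxy)phenyl]-3,5,7-tris(methoxymethoxy)chromane | COCOc1cc(OCOC)cc2c1C[C@H](OCOC)[C@@H](c1ccc(OCOC)c(OCOC)c1)O2 | intermediate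
13 | (2R,3S)-2-[3,4-bis(methoxymethoxy)phenyl]-6,8-diiodo-3,5,7-tris(methoxymethoxy)chromane | COCOc1c(I)c(OCOC)c(I)c2c1C[C@H](OCOC)[C@@H](c1ccc(OCOC)c(OCOC)c1)O2 | intermediate
14 | (2R,3S)-2-[3,4-bis(methoxymethoxy)phenyl]-3,5,7-tris(methoxymethoxy)-6,8-bis[(3S)-3-methylhept-6-en-1-yn-1-yl]chromane | COCOc1c(C#C[C@@H](C)CCC=C)c(OCOC)c(C#C[C@@H](C)CCC=C)c2c1C[C@H](OCOC)[C@@H](c1ccc(OCOC)c(OCOC)c1)O2 | intermediate
15 | bis(hexacarbonyldicobalt) complex of 14, one Co2(CO)6 unit bridging each alkyne | COCOc1c(C34C5([C@@H](C)CCC=C)[Co]3(=C=O)(=C=O)(=C=O)[Co]45(=C=O)(=C=O)=C=O)c(OCOC)c(C34C5([C@@H](C)CCC=C)[Co]3(=C=O)(=C=O)(=C=O)[Co]45(=C=O)(=C=O)=C=O)c2c1C[C@H](OCOC)[C@@H](c1ccc(OCOC)c(OCOC)c1)O2 | intermediate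
16 | (2R,3S)-2-[3,4-bis(methoxymethoxy)phenyl]-3,5,7-tris(methoxymethoxy)-6,8-bis[(4S,6aR)-4-methyl-2-oxo-1,2,4,5,6,6a-hexahydropentalen-3-yl]chromane | COCOc1c(C3=C4[C@@H](C)CC[C@@H]4CC3=O)c(OCOC)c(C3=C4[C@@H](C)CC[C@@H]4CC3=O)c2c1C[C@H](OCOC)[C@@H](c1ccc(OCOC)c(OCOC)c1)O2 | intermediate
17 | mixture of C1 epimers of 18 (pentalene C1 undefined in each arm; 3aR,6S,6aR) | COCOc1c(C3[C@H]4[C@H](CC[C@@H]4C)CC3=O)c(OCOC)c(C3[C@H]4[C@H](CC[C@@H]4C)CC3=O)c2c1C[C@H](OCOC)[C@@H](c1ccc(OCOC)c(OCOC)c1)O2 | intermediate
18 | (2R,3S)-2-[3,4-bis(methoxymethoxy)phenyl]-3,5,7-tris(methoxymethoxy)-6,8-bis[(1R,3aR,6S,6aR)-6-methyl-2-oxooctahydropentalen-1-yl]chromane | COCOc1c([C@H]3[C@H]4[C@H](CC[C@@H]4C)CC3=O)c(OCOC)c([C@H]3[C@H]4[C@H](CC[C@@H]4C)CC3=O)c2c1C[C@H](OCOC)[C@@H](c1ccc(OCOC)c(OCOC)c1)O2 | intermediate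
19 | (2R,3S)-2-[3,4-bis(methoxymethoxy)phenyl]-3,5,7-tris(methoxymethoxy)-6,8-bis[(1R,2E,3aR,6S,6aR)-2-(hydroxyimino)-6-methyloctahydropentalen-1-yl]chromane | COCOc1c([C@H]3[C@H]4[C@H](CC[C@@H]4C)C/C3=N\O)c(OCOC)c([C@H]3[C@H]4[C@H](CC[C@@H]4C)C/C3=N\O)c2c1C[C@H](OCOC)[C@@H](c1ccc(OCOC)c(OCOC)c1)O2 | intermediate
20 | bis[O-(4-methylbenzenesulfonyl)] derivative of bis-oxime 19 (E at both C=N) | COCOc1c([C@H]3[C@H]4[C@H](CC[C@@H]4C)C/C3=N\OS(=O)(=O)c5ccc(C)cc5)c(OCOC)c([C@H]3[C@H]4[C@H](CC[C@@H]4C)C/C3=N\OS(=O)(=O)c5ccc(C)cc5)c2c1C[C@H](OCOC)[C@@H](c1ccc(OCOC)c(OCOC)c1)O2 | intermediate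
21 | (2R,3S)-2-[3,4-bis(methoxymethoxy)phenyl]-3,5,7-tris(methoxymethoxy)-6,8-bis[(1R,4aR,7S,7aR)-7-methyl-3-oxooctahydro-1H-cyclopenta[c]pyridin-1-yl]chromane | COCOc1c([C@H]3[C@H]4[C@H](CC[C@@H]4C)CC(=O)N3)c(OCOC)c([C@H]3[C@H]4[C@H](CC[C@@H]4C)CC(=O)N3)c2c1C[C@H](OCOC)[C@@H](c1ccc(OCOC)c(OCOC)c1)O2 | intermediate
22 | (2R,3S)-2-[3,4-bis(methoxymethoxy)phenyl]-3,5,7-tris(methoxymethoxy)-6,8-bis[(1R,4aR,7S,7aR)-2,7-dimethyl-3-oxooctahydro-1H-cyclopenta[c]pyridin-1-yl]chromane | COCOc1c([C@H]3[C@H]4[C@H](CC[C@@H]4C)CC(=O)N3C)c(OCOC)c([C@H]3[C@H]4[C@H](CC[C@@H]4C)CC(=O)N3C)c2c1C[C@H](OCOC)[C@@H](c1ccc(OCOC)c(OCOC)c1)O2 | intermediate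
23 | (2R,3S)-2-[3,4-bis(methoxymethoxy)phenyl]-3,5,7-tris(methoxymethoxy)-6,8-bis[(1R,4R,4aS,7S,7aR)-2,4,7-trimethyl-3-oxooctahydro-1H-cyclopenta[c]pyridin-1-yl]chromane | COCOc1c([C@H]3[C@H]4[C@H](CC[C@@H]4C)[C@@H](C)C(=O)N3C)c(OCOC)c([C@H]3[C@H]4[C@H](CC[C@@H]4C)[C@@H](C)C(=O)N3C)c2c1C[C@H](OCOC)[C@@H](c1ccc(OCOC)c(OCOC)c1)O2 | intermediate
24 | (2R,3S)-2-[3,4-bis(methoxymethoxy)phenyl]-3,5,7-tris(methoxymethoxy)-6,8-bis[(1R,4R,4aR,7S,7aR)-2,4,7-trimethyloctahydro-1H-cyclopenta[c]pyridin-1-yl]chromane | COCOc1c([C@H]3[C@H]4[C@H](CC[C@@H]4C)[C@@H](C)CN3C)c(OCOC)c([C@H]3[C@H]4[C@H](CC[C@@H]4C)[C@@H](C)CN3C)c2c1C[C@H](OCOC)[C@@H](c1ccc(OCOC)c(OCOC)c1)O2 | intermediate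
25 | (2R,3S)-2-(3,4-dihydroxyphenyl)-6,8-bis[(1R,4R,4aR,7S,7aR)-2,4,7-trimethyloctahydro-1H-cyclopenta[c]pyridin-1-yl]chromane-3,5,7-triol | C[C@H]1CN(C)[C@@H](c2c(O)c3c(c([C@H]4[C@H]5[C@H](CC[C@@H]5C)[C@@H](C)CN4C)c2O)O[C@H](c2ccc(O)c(O)c2)[C@@H](O)C3)[C@H]2[C@@H]1CC[C@@H]2C | target

## Step count and least certain steps

Total: 18 steps. Longest linear sequence: 16 steps (steps 1–7, then 10–18); the catechin branch (steps 8 and 9) joins at step 10.

**Step 11 (key step).**
- Risk: alkene insertion at a cobalt cluster wedged between two ortho oxygens may be slow, so decomplexation or alkyne reduction could compete. An imperfect facial preference at C4a would be multiplied over two arms.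
- Fallback (sets out from 10 and 13, returns at 16): the hindered aryl group is taken out of the cycloaddition. Enyne 10 would be silylated (n-BuLi, Me3SiCl) to (S)-trimethyl(3-methylhept-6-en-1-yn-1-yl)silane F1. Its Pauson–Khand reaction (Co2(CO)8, then N-oxide) is the best-precedented case of propargylic control for a bulky alkyne substituent and should give (4S,6aR)-4-methyl-3-(trimethylsilyl)-4,5,6,6a-tetrahydropentalen-2(1H)-one F2. Ipso-iododesilylation with ICl would give (4S,6aR)-3-iodo-4-methyl-4,5,6,6a-tetrahydropentalen-2(1H)-one F3. Diiodide 13 would be converted by iodine–lithium exchange (t-BuLi) and ZnCl2 into the 6,8-bis(chlorozincio) derivative of penta-O-methoxymethylcatechin F4. A twofold Negishi coupling of F4 with F3 (Pd(OAc)2, SPhos, THF) would give 16.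

**Step 14.**
- Risk: heterolysis of the C1–C3 bond (Beckmann fragmentation) may outrun migration, because the migrating carbon is benzylic to a tri-oxygenated ring. Partial loss of oxime geometry would also let C4 migrate.
- Fallback (sets out from 18, returns at 22): oxygen is inserted first and then exchanged for nitrogen. Baeyer–Villiger oxidation of 18 (mCPBA, NaHCO3), in which C1 migrates with retention, would give the bis-lactone 6,8-bis[(1R,4aR,7S,7aR)-7-methyl-3-oxooctahydrocyclopenta[c]pyran-1-yl] penta-O-methoxymethylcatechin F5. Aminolysis with methylamine would give the bis(hydroxy amide) 6,8-bis{(R)-hydroxy[(1R,2R,5S)-5-methyl-2-(2-(methylamino)-2-oxoethyl)cyclopentyl]methyl} penta-O-methoxymethylcatechin F6. Activation of the benzylic hydroxyls (MsCl, Et3N) should ionise C1, and the amide nitrogen would close the six-membered ring to 22. In that closure H7a is expected to eclipse the aryl plane (allylic 1,3-strain), which leads to the aryl group cis to H7a.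

**Step 12.**
- Risk: hydrogen-atom transfer to the tetrasubstituted C7a, shielded by the ortho substituents of the twisted aryl group, may be slow; 1,2-reduction or delivery to the wrong face could compete.
- Fallback (sets out from 16, returns at 18): the catalytic radical reduction is replaced by a dissolving-metal electron-transfer reduction (Li, NH3–THF, t-BuOH, −78 °C, limited lithium so that the aryl ethers and the flavan C2–O1 bond are spared). The C7a carbanion is protonated under thermodynamic control to the cis-fused ketone, and C1 is equilibrated as before. This makes no new compound, F0.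

**Step 10.**
- Risk: oxidative addition to the very electron-rich, doubly ortho-substituted iodide may be slow, so the second coupling could stall; copper-mediated dimerisation would consume 10.
- Fallback (sets out from 10 and 13, returns at 14): a copper-free Negishi coupling. Enyne 10 would be deprotonated (n-BuLi) and transmetalated with ZnCl2 to chloro[(3S)-3-methylhept-6-en-1-yn-1-yl]zinc F7, which would be coupled twice with 13 (Pd(OAc)2, XPhos, THF, 60 °C).

**Step 18.**
- Risk: the acid needed for the aliphatic 3-O-acetal may ionise a benzylic C1–N bond once the ortho and para oxygens are free, which would epimerise C1. The free polyphenol amine may also oxidise during neutralisation.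
- Fallback (sets out from 23, returns at 25): the last two steps are exchanged. Acid methanolysis at the lactam stage, where nitrogen is an amide and C1–N cannot ionise, would give (2R,3S)-2-(3,4-dihydroxyphenyl)-3,5,7-trihydroxy-6,8-bis[(1R,4R,4aS,7S,7aR)-2,4,7-trimethyl-3-oxooctahydro-1H-cyclopenta[c]pyridin-1-yl]chromane F8. Reduction with excess LiAlH4 (the phenols are carried as aluminates) would then give 25 without any acid after the amines are formed.

## Further compounds

F1 | step 11 | (S)-trimethyl(3-methylhept-6-en-1-yn-1-yl)silane | C[Si](C)(C)C#C[C@@H](C)CCC=C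
F2 | step 11 | (4S,6aR)-4-methyl-3-(trimethylsilyl)-4,5,6,6a-tetrahydropentalen-2(1H)-one | C[Si](C)(C)C1=C2[C@@H](C)CC[C@@H]2CC1=O
F3 | step 11 | (4S,6aR)-3-iodo-4-methyl-4,5,6,6a-tetrahydropentalen-2(1H)-one | IC1=C2[C@@H](C)CC[C@@H]2CC1=O
F4 | step 11 | [(2R,3S)-2-[3,4-bis(methoxymethoxy)phenyl]-3,5,7-tris(methoxymethoxy)chromane-6,8-diyl]bis(chlorozinc) | COCOc1c([Zn]Cl)c(OCOC)c([Zn]Cl)c2c1C[C@H](OCOC)[C@@H](c1ccc(OCOC)c(OCOC)c1)O2
F5 | step 14 | (2R,3S)-2-[3,4-bis(methoxymethoxy)phenyl]-3,5,7-tris(methoxymethoxy)-6,8-bis[(1R,4aR,7S,7aR)-7-methyl-3-oxooctahydrocyclopenta[c]pyran-1-yl]chromane | COCOc1c([C@H]3[C@H]4[C@H](CC[C@@H]4C)CC(=O)O3)c(OCOC)c([C@H]3[C@H]4[C@H](CC[C@@H]4C)CC(=O)O3)c2c1C[C@H](OCOC)[C@@H](c1ccc(OCOC)c(OCOC)c1)O2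
F6 | step 14 | (2R,3S)-2-[3,4-bis(methoxymethoxy)phenyl]-3,5,7-tris(methoxymethoxy)-6,8-bis{(R)-hydroxy[(1R,2R,5S)-5-methyl-2-(2-(methylamino)-2-oxoethyl)cyclopentyl]methyl}chromane | COCOc1c([C@H](O)[C@H]3[C@H](CC[C@@H]3C)CC(=O)NC)c(OCOC)c([C@H](O)[C@H]3[C@H](CC[C@@H]3C)CC(=O)NC)c2c1C[C@H](OCOC)[C@@H](c1ccc(OCOC)c(OCOC)c1)O2
F0 | step 12 | none | none
F7 | step 10 | chloro[(3S)-3-methylhept-6-en-1-yn-1-yl]zinc | Cl[Zn]C#C[C@@H](C)CCC=C
F8 | step 18 | (2R,3S)-2-(3,4-dihydroxyphenyl)-3,5,7-trihydroxy-6,8-bis[(1R,4R,4aS,7S,7aR)-2,4,7-trimethyl-3-oxooctahydro-1H-cyclopenta[c]pyridin-1-yl]chromane | Oc1c([C@H]3[C@H]4[C@H](CC[C@@H]4C)[C@@H](C)C(=O)N3C)c(O)c([C@H]3[C@H]4[C@H](CC[C@@H]4C)[C@@H](C)C(=O)N3C)c2c1C[C@H](O)[C@@H](c1ccc(O)c(O)c1)O2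
A1 | alternative 1 | 1,3-bis[(1S,4R,4aR,7S,7aR)-2,4,7-trimethyloctahydro-1H-cyclopenta[c]pyridin-1-yl]propan-2-one | O=C(C[C@H]1[C@H]2[C@H](CC[C@@H]2C)[C@@H](C)CN1C)C[C@H]1[C@H]2[C@H](CC[C@@H]2C)[C@@H](C)CN1C
A2 | alternative 1 | 2-{[(4S,5S)-5-(3,4-diacetoxyphenyl)-2-oxo-1,3-dioxolan-4-yl]methyl}propanedioyl dichloride | ClC(=O)C(C(Cl)=O)C[C@@H]1OC(=O)O[C@H]1c1ccc(OC(C)=O)c(OC(C)=O)c1
A3 | alternative 1 | 2-{[(4S,5S)-5-(3,4-diacetoxyphenyl)-2-oxo-1,3-dioxolan-4-yl]methyl}-4,6-bis[(1R,4R,4aR,7S,7aR)-2,4,7-trimethyloctahydro-1H-cyclopenta[c]pyridin-1-yl]benzene-1,3,5-triol | Oc1c([C@H]3[C@H]4[C@H](CC[C@@H]4C)[C@@H](C)CN3C)c(O)c([C@H]3[C@H]4[C@H](CC[C@@H]4C)[C@@H](C)CN3C)c(O)c1C[C@@H]2OC(=O)O[C@H]2c1ccc(OC(C)=O)c(OC(C)=O)c1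
A4 | alternative 2 | (2R,3S)-2-[3,4-bis(methoxymethoxy)phenyl]-3,5,7-tris(methoxymethoxy)-6,8-bis{(5R,6R)-5-[(2S)-5-[(1,3-dioxoisoindolin-2-yl)oxy]-5-oxopentan-2-yl]-1,3-dimethyl-2-oxo-1,2,5,6-tetrahydropyridin-6-yl}chromane | COCOc1c([C@H]3[C@H]([C@@H](C)CCC(=O)ON4C(=O)c5ccccc5C4=O)C=C(C)C(=O)N3C)c(OCOC)c([C@H]3[C@H]([C@@H](C)CCC(=O)ON4C(=O)c5ccccc5C4=O)C=C(C)C(=O)N3C)c2c1C[C@H](OCOC)[C@@H](c1ccc(OCOC)c(OCOC)c1)O2
A5 | alternative 2 | (2R,3S)-2-[3,4-bis(methoxymethoxy)phenyl]-3,5,7-tris(methoxymethoxy)-6,8-bis[(1R,4R,4aS,7S,7aR)-2,4,7-trimethyl-3-oxooctahydro-1H-cyclopenta[c]pyridin-1-yl]chromane (identical with 23) | COCOc1c([C@H]3[C@H]4[C@H](CC[C@@H]4C)[C@@H](C)C(=O)N3C)c(OCOC)c([C@H]3[C@H]4[C@H](CC[C@@H]4C)[C@@H](C)C(=O)N3C)c2c1C[C@H](OCOC)[C@@H](c1ccc(OCOC)c(OCOC)c1)O2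
A6 | alternative 3 | 5-{[(1S)-1-[3,4-bis(methoxymethoxy)phenyl]prop-2-en-1-yl]oxy}-6-ethenyl-2,4-bis[(1R,4R,4aR,7S,7aR)-2,4,7-trimethyloctahydro-1H-cyclopenta[c]pyridin-1-yl]benzene-1,3-diol | Oc1c([C@H]3[C@H]4[C@H](CC[C@@H]4C)[C@@H](C)CN3C)c(O)c([C@H]3[C@H]4[C@H](CC[C@@H]4C)[C@@H](C)CN3C)c(O[C@@H](C=C)c2ccc(OCOC)c(OCOC)c2)c1C=C
A7 | alternative 3 | (2S)-2-[3,4-bis(methoxymethoxy)phenyl]-6,8-bis[(1R,4R,4aR,7S,7aR)-2,4,7-trimethyloctahydro-1H-cyclopenta[c]pyridin-1-yl]-2H-chromene-5,7-diol | Oc1c([C@H]3[C@H]4[C@H](CC[C@@H]4C)[C@@H](C)CN3C)c(O)c([C@H]3[C@H]4[C@H](CC[C@@H]4C)[C@@H](C)CN3C)c2c1C=C[C@@H](c1ccc(OCOC)c(OCOC)c1)O2
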